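**Plan**
- Retrosynthesis: first the phenol O–benzyl bond (protecting group) is cut, then the C1–C2 bond of the nonadecyl chain (O–CH2 | CH2–C17H35), then the carboxylate O–CH2 bond of an O-acylglycolic acid.
- Enabling feature: C1 of the chain carries the ester oxygen, so it maps onto the α-carbon of an O-acylglycolic acid; loss of CO2 from this acid gives an oxygen-stabilised (acyloxy)methyl radical. C2 is the end of an unbranched, unfunctionalised C18 chain and maps onto nonadecanoic acid.
- Forward: the aryl-propanoic acid is O-alkylated with tert-butyl bromoacetate, the tert-butyl ester is cleaved, and the resulting acid is activated as its N-acyloxyphthalimide. Nonadecanoic acid is activated in the same way.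
- The two redox-active esters are joined at nickel under electroreduction with loss of two CO2 (a union of two like-polarity carbons); hydrogenolysis then frees the phenol.
- The molecule has no ring to build and no stereocentre, so no stereocontrol is needed.

Key step: step 5

Remark: the target is achiral (no stereocentre, no stereogenic double bond), so the question of the enantiomer does not arise. 3-[4-(Benzyloxy)phenyl]propanoic acid, tert-butyl bromoacetate and nonadecanoic acid are taken as purchased.

**Step 1**
Reactants: 1 3-[4-(benzyloxy)phenyl]propanoic acid; 2 tert-butyl bromoacetate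
Product: 3 2-tert-butoxy-2-oxoethyl 3-[4-(benzyloxy)phenyl]propanoate
Conditions: Cs2CO3 (0.55 equiv), 2 (1.1 equiv), DMF, rt
Reagents that add atoms: none
Why: SN2 O-alkylation of a caesium carboxylate by an α-bromo ester should be clean because the phenol is already benzylated and the carboxylate is the only nucleophile.

**Step 2**
Reactants: 3 2-tert-butoxy-2-oxoethyl 3-[4-(benzyloxy)phenyl]propanoate
Product: 4 2-({3-[4-(benzyloxy)phenyl]propanoyl}oxy)acetic acid
Conditions: TFA/CH2Cl2 (1:3), 0 °C to rt, short reaction time
Reagents that add atoms: none
Why: Acidolysis of a tert-butyl ester (loss of the tert-butyl cation as isobutene) should leave the primary acyloxyacetate ester and, on brief exposure, the benzyl aryl ether untouched.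

**Step 3**
Reactants: 4 2-({3-[4-(benzyloxy)phenyl]propanoyl}oxy)acetic acid
Product: 5 1,3-dioxoisoindolin-2-yl 2-({3-[4-(benzyloxy)phenyl]propanoyl}oxy)acetate
Conditions: N-hydroxyphthalimide (1.1 equiv), DIC (1.1 equiv), DMAP (5 mol%), CH2Cl2, 0 °C to rt
Reagents that add atoms: N-hydroxyphthalimide, ON1C(=O)c2ccccc2C1=O
Why: Carbodiimide-mediated (Steglich-type) esterification of the acid with N-hydroxyphthalimide should give the redox-active ester; no free OH or NH competes.

**Step 4**
Reactants: 6 nonadecanoic acid
Product: 7 1,3-dioxoisoindolin-2-yl nonadecanoate
Conditions: N-hydroxyphthalimide (1.1 equiv), DIC (1.1 equiv), DMAP (5 mol%), CH2Cl2/THF, rt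
Reagents that add atoms: N-hydroxyphthalimide, ON1C(=O)c2ccccc2C1=O
Why: The same carbodiimide esterification on an unfunctionalised fatty acid should give a crystalline redox-active ester.

**Step 5**
Reactants: 5 1,3-dioxoisoindolin-2-yl 2-({3-[4-(benzyloxy)phenyl]propanoyl}oxy)acetate; 7 1,3-dioxoisoindolin-2-yl nonadecanoate
Product: 8 nonadecyl 3-[4-(benzyloxy)phenyl]propanoate
Conditions: 5 (1 equiv), 7 (3 equiv), NiCl2·6H2O (20 mol%), 2,2':6',2''-terpyridine (20 mol%), AgNO3 (0.3 equiv), NMP/THF, undivided cell, Mg(+)/RVC(−), constant current, rt; aq. HCl work-up
Reagents that add atoms: none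
Why: At the silver-coated cathode the Ni(II)/terpyridine complex is reduced to low-valent nickel, which passes one electron to each N-acyloxyphthalimide; N–O cleavage and loss of CO2 then give the primary octadecyl radical from 7 and the oxygen-stabilised (acyloxy)methyl radical from 5, while the magnesium anode supplies the two electrons. Nickel captures one radical as an alkyl-nickel species, takes up the second and forms the CH2–CH2 bond by C(sp3)–C(sp3) reductive elimination, so two carbons that both start as acyl electrophiles are joined under net reduction. The closest known reaction type is the nickel-electrocatalytic doubly decarboxylative C(sp3)–C(sp3) cross-coupling of two redox-active esters, which accepts α-oxygenated acid partners and is the reductive counterpart of a mixed Kolbe electrolysis. No ring is closed and no stereocentre is formed. The step needs cross-coupling over homo-coupling and reduction of the N–O bonds in preference to the two ordinary esters and the benzyl ether; the first should be secured by the threefold excess of the cheap fatty ester 7 and the different character of the two radicals (nucleophilic alkyl versus α-acyloxy), the second by the much less negative reduction potential of N-acyloxyphthalimides. The homo-coupled by-products expected (a C36 alkane and a glycol diester) differ strongly in polarity from 8 and should be removable by chromatography.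

**Step 6**
Reactants: 8 nonadecyl 3-[4-(benzyloxy)phenyl]propanoate
Product: 9 nonadecyl 3-(4-hydroxyphenyl)propanoate
Conditions: H2 (1 atm), 10% Pd/C, EtOAc/THF, rt
Reagents that add atoms: none
Why: Catalytic hydrogenolysis of a benzyl aryl ether should free the phenol without touching the saturated alkyl ester.

**Compound list**
1 | 3-[4-(benzyloxy)phenyl]propanoic acid | OC(=O)CCc1ccc(OCc2ccccc2)cc1 | starting material
2 | tert-butyl bromoacetate | CC(C)(C)OC(=O)CBr | starting material
3 | 2-tert-butoxy-2-oxoethyl 3-[4-(benzyloxy)phenyl]propanoate | CC(C)(C)OC(=O)COC(=O)CCc1ccc(OCc2ccccc2)cc1 | intermediate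
4 | 2-({3-[4-(benzyloxy)phenyl]propanoyl}oxy)acetic acid | OC(=O)COC(=O)CCc1ccc(OCc2ccccc2)cc1 | intermediate
5 | 1,3-dioxoisoindolin-2-yl 2-({3-[4-(benzyloxy)phenyl]propanoyl}oxy)acetate | O=C(CCc1ccc(OCc2ccccc2)cc1)OCC(=O)ON1C(=O)c2ccccc2C1=O | intermediate
6 | nonadecanoic acid | CCCCCCCCCCCCCCCCCCC(=O)O | starting material
7 | 1,3-dioxoisoindolin-2-yl nonadecanoate | CCCCCCCCCCCCCCCCCCC(=O)ON1C(=O)c2ccccc2C1=O | intermediate
8 | nonadecyl 3-[4-(benzyloxy)phenyl]propanoate | CCCCCCCCCCCCCCCCCCCOC(=O)CCc1ccc(OCc2ccccc2)cc1 | intermediate
9 | nonadecyl 3-(4-hydroxyphenyl)propanoate | CCCCCCCCCCCCCCCCCCCOC(=O)CCc1ccc(O)cc1 | target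

**Step count**
Total steps: 6. Longest linear sequence: 5 steps (steps 1, 2, 3, 5, 6); step 4 is a one-step side branch.

**Steps most likely to fail**

Step 5. The two radicals may pair statistically, so that homo-coupling and premature reduction of the alkyl-nickel intermediates consume the limiting ester 5, and the activated ester 5 may be lost at the cathode before it couples. The fallback sets out from 5 and comes back to the route at 8. Commercial 1-bromooctadecane (CCCCCCCCCCCCCCCCCCBr) would be converted with magnesium in THF into octadecylmagnesium bromide F1, which would be transmetallated with ZnCl2 (0.5 equiv) to dioctadecylzinc F2. F2 (2 equiv) would then be coupled with 5 under NiCl2·glyme and 4,4'-di-tert-butyl-2,2'-bipyridine in THF/DMF at rt, a nickel-catalysed decarboxylative alkyl–alkyl Negishi coupling of a redox-active ester, to give 8. Only one radical is generated here and it meets a preformed alkyl-metal, so the cross-selectivity question disappears; the organozinc should tolerate both esters.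

Step 3. The activated α-acyloxy N-acyloxyphthalimide may hydrolyse during work-up and chromatography, or the O-acylisourea may rearrange to an N-acylurea before it is trapped. The fallback sets out from 4 and comes back to the route at 8, bypassing steps 3 to 5. The free acid 4 would be coupled directly with 1-bromooctadecane by dual iridium-photoredox/nickel catalysis (Ir[dF(CF3)ppy]2(dtbbpy)PF6, NiCl2·glyme, 4,4'-dimethoxy-2,2'-bipyridine, K2CO3, MeCN with a little water, blue LEDs). This is a decarboxylative C(sp3)–C(sp3) coupling of an α-oxy carboxylate with a primary alkyl bromide, in which photo-oxidation of the carboxylate and loss of CO2 give the same (acyloxy)methyl radical. This fallback makes no new compound (none F0).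

Step 2. The acid may partly remove the benzyl ether, the tert-butyl cation may alkylate the electron-rich ring, or the acyloxyacetate linkage may be cleaved. The fallback sets out from 1 and comes back to the route at 4. The caesium salt of 1 would be alkylated with allyl bromoacetate (C=CCOC(=O)CBr) in DMF to give 2-(allyloxy)-2-oxoethyl 3-[4-(benzyloxy)phenyl]propanoate F3. The allyl ester would then be removed under neutral conditions with Pd(PPh3)4 (cat.) and morpholine in THF at rt (Tsuji–Trost deallylation) to give 4.

**Further compounds**
F1 | step 5 | octadecylmagnesium bromide | CCCCCCCCCCCCCCCCCC[Mg]Br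
F2 | step 5 | dioctadecylzinc | CCCCCCCCCCCCCCCCCC[Zn]CCCCCCCCCCCCCCCCCC
F0 | step 3 | none | none
F3 | step 2 | 2-(allyloxy)-2-oxoethyl 3-[4-(benzyloxy)phenyl]propanoate | C=CCOC(=O)COC(=O)CCc1ccc(OCc2ccccc2)cc1
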